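**Retrosynthetic overview**

1. Numbering (elemane convention): C10 = quaternary carbon (CH3, vinyl), C5 = CH bearing the 3-hydroxyprop-1-en-2-yl group (C15 = its CH2OH), C6 = lactone CH–O, C7 = ring-fusion CH, C8 = CH–O(acyl), C9 = CH2, C11/C12 = lactone CH(CH3)/C=O. Target ⇐ acylation of the C8 alcohol 29 with the protected (S)-acid 10, then acidic deprotection.
2. 29 ⇐ open-chain aldehyde–enoate 25 in one SmI2 cascade: the C6 ketyl adds 6-exo to C7 (bond C6–C7, closing the cyclohexane C5–C6–C7–C8–C9–C10), then the C6 alkoxide closes the γ-lactone O–C6–C7–C11–C12 on the ester.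
3. Enabling feature: the C6–C7 bond is shared by both rings, C6 carries the lactone oxygen (a latent aldehyde) and C7 is β to the lactone carbonyl C12 (a latent enoate β-carbon); the four contiguous substituents at C5–C8 are all-trans, hence all equatorial, which is what a chair transition state delivers.
4. 25 ⇐ acid 22 ⇐ enantioselective Ireland–Claisen rearrangement of allyl ester 20, which forms C5–C10, the vinyl group and both stereocentres.
5. 20 ⇐ acid 4 (from monomethyl itaconate) + (E)-allylic alcohol 16 (C8 from (R)-glycidyl PMB ether via acetylide opening and carboalumination), then Wittig olefination. Ring order: no ring before step 17, then cyclohexane, then lactone.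

Key step: step 17

Assumption: the (S,S)-diazaborolidine bromide is taken to select the enolate face that leads to the (2S,3R)-acid 22, by analogy with geranyl-type esters; if the sense is the opposite, the (R,R)-reagent is used in step 14 with nothing else changed.

**Route**

Step 1
Reactants: 1 4-methyl hydrogen 2-methylidenebutanedioate (monomethyl itaconate)
Product: 2 methyl 3-(hydroxymethyl)but-3-enoate
Conditions: BH3·SMe2 (1.05 equiv), THF, −15 → 0 °C; MeOH quench; used directly
Reagents that add atoms: none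
Why: Chemoselective borane reduction of a carboxylic acid (via the acyloxyborane) in the presence of a methyl ester, the electron-poor 1,1-disubstituted alkene being slow to hydroborate at this temperature; no stereocentre is formed.

Step 2
Reactants: 2 methyl 3-(hydroxymethyl)but-3-enoate
Product: 3 methyl 3-({[tert-butyl(dimethyl)silyl]oxy}methyl)but-3-enoate
Conditions: TBSCl, imidazole, CH2Cl2, 0 °C
Reagents that add atoms: tert-butyl(chloro)dimethylsilane, CC(C)(C)[Si](C)(C)Cl
Why: Standard silylation of a primary allylic alcohol, done at once so that the γ-hydroxy ester cannot lactonise.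

Step 3
Reactants: 3 methyl 3-({[tert-butyl(dimethyl)silyl]oxy}methyl)but-3-enoate
Product: 4 3-({[tert-butyl(dimethyl)silyl]oxy}methyl)but-3-enoic acid
Conditions: LiOH (1.5 equiv), THF–H2O, 0 °C; 1 M HCl to pH 4 at 0 °C
Reagents that add atoms: lithium hydroxide, [Li+].[OH-]
Why: Saponification of an unhindered methyl ester at 0 °C, where the carboxylate forms faster than the β,γ-double bond can move into conjugation.

Step 4
Reactants: 5 methyl 2-[(4S)-2,2-dimethyl-1,3-dioxolan-4-yl]acetate
Product: 7 methyl 3-(dimethylamino)-2-[(4S)-2,2-dimethyl-1,3-dioxolan-4-yl]propanoate (C2 epimers), via lithium enolate 6 (not isolated)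
Conditions: LiN(i-Pr)2 (1.1 equiv), THF, −78 °C; CH2=NMe2+ I− (1.5 equiv), −78 → −20 °C
Reagents that add atoms: N,N-dimethylmethyleneiminium iodide, C=[N+](C)C.[I-]
Why: Ester enolate Mannich reaction (aminomethylation) run cold so that the enolate is trapped before it can expel the dioxolane oxygen; the dioxolane stereocentre is not touched and the new α-centre is destroyed in step 5.

Step 5
Reactants: 7 methyl 3-(dimethylamino)-2-[(4S)-2,2-dimethyl-1,3-dioxolan-4-yl]propanoate
Product: 9 methyl 2-[(4S)-2,2-dimethyl-1,3-dioxolan-4-yl]prop-2-enoate, via trimethylammonium iodide 8 (not isolated)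
Conditions: MeI, CH2Cl2, 23 °C; then DBU, 0 → 23 °C
Reagents that add atoms: none
Why: Exhaustive methylation followed by Hofmann-type (E1cB) elimination of trimethylamine, the ammonium group being a far better leaving group than the ring oxygen, gives the α-methylene ester.

Step 6
Reactants: 9 methyl 2-[(4S)-2,2-dimethyl-1,3-dioxolan-4-yl]prop-2-enoate
Product: 10 2-[(4S)-2,2-dimethyl-1,3-dioxolan-4-yl]prop-2-enoic acid
Conditions: LiOH, THF–H2O, 0 °C; 0.5 M HCl to pH 4 at 0 °C
Reagents that add atoms: lithium hydroxide, [Li+].[OH-]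
Why: Saponification of an acrylate that has no α-hydrogen, so the allylic stereocentre cannot epimerise, with a brief cold acidification that the acetonide tolerates.

Step 7
Reactants: 11 (R)-2-{[(4-methoxybenzyl)oxy]methyl}oxirane
Product: 12 (R)-1-[(4-methoxybenzyl)oxy]pent-4-yn-2-ol
Conditions: LiC≡CH·H2NCH2CH2NH2 (1.5 equiv), DMSO, 15 → 23 °C; H2O
Reagents that add atoms: lithium acetylide–ethylenediamine complex, [Li]C#C.NCCN
Why: SN2 opening of a terminal epoxide by acetylide at the unsubstituted carbon, which leaves the C8 stereocentre of the chiral-pool epoxide untouched.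

Step 8
Reactants: 12 (R)-1-[(4-methoxybenzyl)oxy]pent-4-yn-2-ol
Product: 13 (R)-triethyl({1-[(4-methoxybenzyl)oxy]pent-4-yn-2-yl}oxy)silane
Conditions: TESCl, imidazole, CH2Cl2, 0 °C
Reagents that add atoms: chlorotriethylsilane, CC[Si](Cl)(CC)CC
Why: Standard silylation of the secondary alcohol with a group that can later be removed in the presence of a primary TBS ether.

Step 9
Reactants: 13 (R)-triethyl({1-[(4-methoxybenzyl)oxy]pent-4-yn-2-yl}oxy)silane
Product: 16 (2E,5R)-6-[(4-methoxybenzyl)oxy]-3-methyl-5-[(triethylsilyl)oxy]hex-2-en-1-ol, via alkenyldimethylalane 14 (not isolated), via lithium alkenylaluminate 15 (not isolated)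
Conditions: AlMe3 (2.5 equiv), Cp2ZrCl2 (0.25 equiv), CH2Cl2, 0 → 23 °C; evaporate; n-BuLi, THF, −78 °C; (CH2O)n, −78 → 23 °C; H2O
Reagents that add atoms: trimethylaluminium, C[Al](C)C; paraformaldehyde (as formaldehyde), C=O
Why: Negishi zirconium-catalysed carboalumination adds CH3 and Al syn across the terminal alkyne with methyl on the internal carbon, and the derived aluminate is hydroxymethylated with retention, which fixes the (E)-trisubstituted alkene.

Step 10
Reactants: 16 (2E,5R)-6-[(4-methoxybenzyl)oxy]-3-methyl-5-[(triethylsilyl)oxy]hex-2-en-1-ol; 4 3-({[tert-butyl(dimethyl)silyl]oxy}methyl)but-3-enoic acid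
Product: 17 (2E,5R)-6-[(4-methoxybenzyl)oxy]-3-methyl-5-[(triethylsilyl)oxy]hex-2-en-1-yl 3-({[tert-butyl(dimethyl)silyl]oxy}methyl)but-3-enoate
Conditions: PPh3, DIAD, THF, 0 → 23 °C
Reagents that add atoms: none
Why: Mitsunobu esterification of a primary allylic alcohol, chosen because its neutral conditions avoid base-induced migration of the β,γ-double bond of the acid; no stereocentre is involved.

Step 11
Reactants: 17 the PMB-protected allyl ester
Product: 18 (2E,5R)-6-hydroxy-3-methyl-5-[(triethylsilyl)oxy]hex-2-en-1-yl 3-({[tert-butyl(dimethyl)silyl]oxy}methyl)but-3-enoate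
Conditions: DDQ, CH2Cl2–pH 7 buffer, 0 °C
Reagents that add atoms: none
Why: Oxidative cleavage of the p-methoxybenzyl ether by DDQ, which leaves silyl ethers, the allyl ester and the alkenes alone under buffered conditions.

Step 12
Reactants: 18 the primary alcohol
Product: 19 (2E,5R)-3-methyl-6-oxo-5-[(triethylsilyl)oxy]hex-2-en-1-yl 3-({[tert-butyl(dimethyl)silyl]oxy}methyl)but-3-enoate
Conditions: Dess–Martin periodinane, NaHCO3, CH2Cl2, 0 → 23 °C
Reagents that add atoms: none
Why: Dess–Martin oxidation gives the α-silyloxy aldehyde under buffered, non-epimerising conditions.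

Step 13
Reactants: 19 the α-silyloxy aldehyde
Product: 20 methyl (2E,4R,6E)-8-{[3-({[tert-butyl(dimethyl)silyl]oxy}methyl)but-3-enoyl]oxy}-2,6-dimethyl-4-[(triethylsilyl)oxy]octa-2,6-dienoate
Conditions: Ph3P=C(CH3)CO2Me (1.5 equiv), toluene, 60 °C
Reagents that add atoms: methyl 2-(triphenyl-λ5-phosphanylidene)propanoate, COC(=O)C(C)=P(c1ccccc1)(c1ccccc1)c1ccccc1
Why: Wittig olefination with a stabilised α-methyl ylide gives the (E)-trisubstituted enoate (ester trans to C8) without epimerising the α-silyloxy centre.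

Step 14
Reactants: 20 the allyl ester–enoate
Product: 22 (2S,3R,5R,6E)-2-(3-{[tert-butyl(dimethyl)silyl]oxy}prop-1-en-2-yl)-3-ethenyl-8-methoxy-3,7-dimethyl-8-oxo-5-[(triethylsilyl)oxy]oct-6-enoic acid, via boron ketene acetal 21 (not isolated)
Conditions: (S,S)-2-bromo-4,5-diphenyl-1,3-bis{[3,5-bis(trifluoromethyl)phenyl]sulfonyl}-1,3,2-diazaborolidine (1.2 equiv, preformed), Et3N (3 equiv), toluene–hexane, −78 °C; then 4 °C, 48 h; aqueous work-up
Reagents that add atoms: none
Why: Enantioselective Ireland–Claisen rearrangement in which soft enolisation of the doubly activated α-CH2 gives the boron ketene acetal with the C5 substituent cis to the allyloxy oxygen, a chair transition state with the (E)-alkene (C9 equatorial, C10 methyl axial) fixes the C5/C10 relative configuration (side chain anti to methyl, syn to vinyl), and the C2-symmetric diazaborolidine selects the enolate face and so the absolute configuration.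

Step 15
Reactants: 22 the Claisen acid
Product: 24 methyl (2E,4R,6R,7S)-7-(3-{[tert-butyl(dimethyl)silyl]oxy}prop-1-en-2-yl)-6-ethenyl-8-hydroxy-2,6-dimethyl-4-[(triethylsilyl)oxy]oct-2-enoate, via isobutyl carbonic anhydride 23 (not isolated)
Conditions: i-BuOCOCl, N-methylmorpholine, THF, −15 °C; then NaBH4, H2O–THF, −15 → 0 °C
Reagents that add atoms: none
Why: Mixed carbonic anhydride activation followed by NaBH4 reduces the carboxylic acid to the primary alcohol while the methyl enoate, the alkenes and the silyl ethers are inert to borohydride at this temperature.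

Step 16
Reactants: 24 the primary alcohol
Product: 25 methyl (2E,4R,6R,7S)-7-(3-{[tert-butyl(dimethyl)silyl]oxy}prop-1-en-2-yl)-6-ethenyl-2,6-dimethyl-8-oxo-4-[(triethylsilyl)oxy]oct-2-enoate
Conditions: Dess–Martin periodinane, NaHCO3, CH2Cl2, 0 °C; used at once
Reagents that add atoms: none
Why: Buffered Dess–Martin oxidation gives the β,γ-unsaturated aldehyde without base, so that the α-stereocentre C5 is neither epimerised nor moved into conjugation before the next step.

Step 17
Reactants: 25 the open-chain aldehyde–enoate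
Product: 27 C8-O-triethylsilyl C15-O-TBS trans-fused lactone (mixture of C11 epimers), via hydroxy ester 26 (not isolated)
Conditions: SmI2 (2.5 equiv, 0.1 M in THF), t-BuOH (2.2 equiv), THF, −78 → 0 °C, then 23 °C; aq. NaHCO3
Reagents that add atoms: none
Why: Samarium diiodide reduces the aldehyde to a samarium ketyl at C6, which adds to the β-carbon C7 of the (E)-α-methyl enoate; a second electron gives the trivalent-samarium ester enolate, protonated by t-BuOH to 26, whose samarium alkoxide at C6 then acylates on the C12 methyl ester. The closest known reaction type is the SmI2-mediated ketyl–olefin (aldehyde–acrylate) reductive cyclisation with in-flask lactonisation that gives γ-butyrolactone-fused carbocycles. The cyclohexane closes by 6-exo-trig radical addition and the γ-lactone by 5-exo-trig acyl substitution. C6 and C7 are set in a chair transition state in which the C5 side chain, the C8 silyloxy group and the C10 vinyl group are equatorial and the C10 methyl axial: the ketyl oxygen takes the equatorial position (an axial oxygen would be 1,3-diaxial to the C10 methyl) and the enoate carbon C11 the equatorial position anti to it, which gives the all-trans C5–C8 array and hence the trans-fused lactone, while C11 is formed by unselective protonation and is corrected in step 18. The step needs reduction of the aldehyde before the enoate, secured by working without HMPA at low temperature where the γ-silyloxy enoate is not reduced, and a ring closure that outruns further reduction of the ketyl, secured by the activated acceptor and by the quaternary C10, which preorganises the chain; the vinyl and propenyl groups offer only disfavoured four-membered or endo closures.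

Step 18
Reactants: 27 the lactone as C11 epimers
Product: 28 C8-O-triethylsilyl C15-O-TBS lactone with the C11 methyl cis to H-7
Conditions: KOt-Bu (0.3 equiv), t-BuOH–THF, 0 → 23 °C; AcOH quench
Reagents that add atoms: none
Why: Base-mediated epimerisation through the lactone enolate under thermodynamic control places the C11 methyl on the face of H-7, away from C8 and its equatorial silyloxy group; no β-leaving group is available to the enolate.

Step 19
Reactants: 28 the bis-silylated lactone
Product: 29 (3R,3aS,4R,6R,7S,7aS)-7-(3-{[tert-butyl(dimethyl)silyl]oxy}prop-1-en-2-yl)-6-ethenyl-4-hydroxy-3,6-dimethylhexahydro-1-benzofuran-2(3H)-one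
Conditions: PPTS (0.2 equiv), MeOH–CH2Cl2, 0 °C
Reagents that add atoms: none
Why: Acid-catalysed methanolysis removes the triethylsilyl ether much faster than the primary TBS ether, which frees only the C8 hydroxyl.

Step 20
Reactants: 29 the C8 alcohol; 10 2-[(4S)-2,2-dimethyl-1,3-dioxolan-4-yl]prop-2-enoic acid
Product: 31 (3R,3aS,4R,6R,7S,7aS)-7-(3-{[tert-butyl(dimethyl)silyl]oxy}prop-1-en-2-yl)-6-ethenyl-3,6-dimethyl-2-oxooctahydro-1-benzofuran-4-yl 2-[(4S)-2,2-dimethyl-1,3-dioxolan-4-yl]prop-2-enoate, via trichlorobenzoyl mixed anhydride 30 (not isolated)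
Conditions: 2,4,6-trichlorobenzoyl chloride, Et3N, toluene, 23 °C; then 29, DMAP, toluene, 23 → 40 °C
Reagents that add atoms: none
Why: Yamaguchi esterification acylates the hindered equatorial secondary alcohol with retention at C8, and the acid has no α-hydrogen, so its allylic stereocentre is safe.

Step 21
Reactants: 31 the protected ester
Product: 32 (3R,3aS,4R,6R,7S,7aS)-6-ethenyl-7-(3-hydroxyprop-1-en-2-yl)-3,6-dimethyl-2-oxooctahydro-1-benzofuran-4-yl (3S)-3,4-dihydroxy-2-methylidenebutanoate (target)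
Conditions: CF3CO2H–H2O–THF (1:1:4), 0 → 23 °C
Reagents that add atoms: none
Why: Mild aqueous acid hydrolyses the acetonide and the primary TBS ether in one operation, under conditions too mild and too brief for the liberated 4-hydroxyl to lactonise onto the acrylate ester.

**Compound list**

1 | 4-methyl hydrogen 2-methylidenebutanedioate (monomethyl itaconate) | COC(=O)CC(=C)C(=O)O | starting material
2 | methyl 3-(hydroxymethyl)but-3-enoate | COC(=O)CC(=C)CO | intermediate
3 | methyl 3-({[tert-butyl(dimethyl)silyl]oxy}methyl)but-3-enoate | COC(=O)CC(=C)CO[Si](C)(C)C(C)(C)C | intermediate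
4 | 3-({[tert-butyl(dimethyl)silyl]oxy}methyl)but-3-enoic acid | OC(=O)CC(=C)CO[Si](C)(C)C(C)(C)C | intermediate
5 | methyl 2-[(4S)-2,2-dimethyl-1,3-dioxolan-4-yl]acetate | COC(=O)C[C@H]1COC(C)(C)O1 | starting material
6 | lithium enolate of 5 | COC(O[Li])=C[C@H]1COC(C)(C)O1 | intermediate
7 | methyl 3-(dimethylamino)-2-[(4S)-2,2-dimethyl-1,3-dioxolan-4-yl]propanoate (C2 epimers) | COC(=O)C(CN(C)C)[C@H]1COC(C)(C)O1 | intermediate
8 | {2-[(4S)-2,2-dimethyl-1,3-dioxolan-4-yl]-3-methoxy-3-oxopropyl}trimethylammonium iodide | COC(=O)C(C[N+](C)(C)C)[C@H]1COC(C)(C)O1.[I-] | intermediate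
9 | methyl 2-[(4S)-2,2-dimethyl-1,3-dioxolan-4-yl]prop-2-enoate | COC(=O)C(=C)[C@H]1COC(C)(C)O1 | intermediate
10 | 2-[(4S)-2,2-dimethyl-1,3-dioxolan-4-yl]prop-2-enoic acid | OC(=O)C(=C)[C@H]1COC(C)(C)O1 | intermediate
11 | (R)-2-{[(4-methoxybenzyl)oxy]methyl}oxirane | COc1ccc(COC[C@H]2CO2)cc1 | starting material
12 | (R)-1-[(4-methoxybenzyl)oxy]pent-4-yn-2-ol | C#CC[C@@H](O)COCc1ccc(OC)cc1 | intermediate
13 | (R)-triethyl({1-[(4-methoxybenzyl)oxy]pent-4-yn-2-yl}oxy)silane | C#CC[C@@H](O[Si](CC)(CC)CC)COCc1ccc(OC)cc1 | intermediate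
14 | (E)-alkenyldimethylalane from 13 (CH3 and Al cis) | C[Al](C)/C=C(C)/C[C@@H](O[Si](CC)(CC)CC)COCc1ccc(OC)cc1 | intermediate
15 | lithium butyl(dimethyl)[(E)-alkenyl]aluminate from 14 | [Li+].CCCC[Al-](C)(C)/C=C(C)/C[C@@H](O[Si](CC)(CC)CC)COCc1ccc(OC)cc1 | intermediate
16 | (2E,5R)-6-[(4-methoxybenzyl)oxy]-3-methyl-5-[(triethylsilyl)oxy]hex-2-en-1-ol | OC/C=C(C)/C[C@@H](O[Si](CC)(CC)CC)COCc1ccc(OC)cc1 | intermediate
17 | (2E,5R)-6-[(4-methoxybenzyl)oxy]-3-methyl-5-[(triethylsilyl)oxy]hex-2-en-1-yl 3-({[tert-butyl(dimethyl)silyl]oxy}methyl)but-3-enoate | C=C(CO[Si](C)(C)C(C)(C)C)CC(=O)OC/C=C(C)/C[C@@H](O[Si](CC)(CC)CC)COCc1ccc(OC)cc1 | intermediate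
18 | (2E,5R)-6-hydroxy-3-methyl-5-[(triethylsilyl)oxy]hex-2-en-1-yl 3-({[tert-butyl(dimethyl)silyl]oxy}methyl)but-3-enoate | C=C(CO[Si](C)(C)C(C)(C)C)CC(=O)OC/C=C(C)/C[C@@H](O[Si](CC)(CC)CC)CO | intermediate
19 | (2E,5R)-3-methyl-6-oxo-5-[(triethylsilyl)oxy]hex-2-en-1-yl 3-({[tert-butyl(dimethyl)silyl]oxy}methyl)but-3-enoate | C=C(CO[Si](C)(C)C(C)(C)C)CC(=O)OC/C=C(C)/C[C@@H](O[Si](CC)(CC)CC)C=O | intermediate
20 | methyl (2E,4R,6E)-8-{[3-({[tert-butyl(dimethyl)silyl]oxy}methyl)but-3-enoyl]oxy}-2,6-dimethyl-4-[(triethylsilyl)oxy]octa-2,6-dienoate | C=C(CO[Si](C)(C)C(C)(C)C)CC(=O)OC/C=C(C)/C[C@@H](O[Si](CC)(CC)CC)/C=C(\C)C(=O)OC | intermediate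
21 | boron ketene acetal of 20 with the (S,S)-diazaborolidine (C5 substituent cis to the allyloxy oxygen) | C=C(CO[Si](C)(C)C(C)(C)C)/C=C(\OC/C=C(C)/C[C@@H](O[Si](CC)(CC)CC)/C=C(\C)C(=O)OC)OB1N(S(=O)(=O)c2cc(cc(c2)C(F)(F)F)C(F)(F)F)[C@@H](c2ccccc2)[C@H](c2ccccc2)N1S(=O)(=O)c1cc(cc(c1)C(F)(F)F)C(F)(F)F | intermediate
22 | (2S,3R,5R,6E)-2-(3-{[tert-butyl(dimethyl)silyl]oxy}prop-1-en-2-yl)-3-ethenyl-8-methoxy-3,7-dimethyl-8-oxo-5-[(triethylsilyl)oxy]oct-6-enoic acid | C=C[C@@](C)(C[C@@H](O[Si](CC)(CC)CC)/C=C(\C)C(=O)OC)[C@H](C(=O)O)C(=C)CO[Si](C)(C)C(C)(C)C | intermediate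
23 | isobutyl carbonic anhydride of 22 | C=C[C@@](C)(C[C@@H](O[Si](CC)(CC)CC)/C=C(\C)C(=O)OC)[C@H](C(=O)OC(=O)OCC(C)C)C(=C)CO[Si](C)(C)C(C)(C)C | intermediate
24 | methyl (2E,4R,6R,7S)-7-(3-{[tert-butyl(dimethyl)silyl]oxy}prop-1-en-2-yl)-6-ethenyl-8-hydroxy-2,6-dimethyl-4-[(triethylsilyl)oxy]oct-2-enoate | C=C[C@@](C)(C[C@@H](O[Si](CC)(CC)CC)/C=C(\C)C(=O)OC)[C@H](CO)C(=C)CO[Si](C)(C)C(C)(C)C | intermediate
25 | methyl (2E,4R,6R,7S)-7-(3-{[tert-butyl(dimethyl)silyl]oxy}prop-1-en-2-yl)-6-ethenyl-2,6-dimethyl-8-oxo-4-[(triethylsilyl)oxy]oct-2-enoate | C=C[C@@](C)(C[C@@H](O[Si](CC)(CC)CC)/C=C(\C)C(=O)OC)[C@H](C=O)C(=C)CO[Si](C)(C)C(C)(C)C | intermediate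
26 | all-trans cyclohexanol hydroxy ester (C6–OH free, C7 bearing CH(CH3)CO2CH3, C11 epimers) | C=C[C@@]1(C)C[C@@H](O[Si](CC)(CC)CC)[C@H](C(C)C(=O)OC)[C@@H](O)[C@@H]1C(=C)CO[Si](C)(C)C(C)(C)C | intermediate
27 | C8-O-triethylsilyl C15-O-TBS trans-fused lactone (C11 epimers) | C=C[C@@]1(C)C[C@@H](O[Si](CC)(CC)CC)[C@H]2[C@@H](OC(=O)C2C)[C@@H]1C(=C)CO[Si](C)(C)C(C)(C)C | intermediate
28 | C8-O-triethylsilyl C15-O-TBS trans-fused lactone with the C11 methyl cis to H-7 | C=C[C@@]1(C)C[C@@H](O[Si](CC)(CC)CC)[C@H]2[C@@H](OC(=O)[C@@H]2C)[C@@H]1C(=C)CO[Si](C)(C)C(C)(C)C | intermediate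
29 | (3R,3aS,4R,6R,7S,7aS)-7-(3-{[tert-butyl(dimethyl)silyl]oxy}prop-1-en-2-yl)-6-ethenyl-4-hydroxy-3,6-dimethylhexahydro-1-benzofuran-2(3H)-one | C=C[C@@]1(C)C[C@@H](O)[C@H]2[C@@H](OC(=O)[C@@H]2C)[C@@H]1C(=C)CO[Si](C)(C)C(C)(C)C | intermediate
30 | 2-[(4S)-2,2-dimethyl-1,3-dioxolan-4-yl]prop-2-enoic 2,4,6-trichlorobenzoic anhydride | O=C(OC(=O)c1c(Cl)cc(Cl)cc1Cl)C(=C)[C@H]1COC(C)(C)O1 | intermediate
31 | (3R,3aS,4R,6R,7S,7aS)-7-(3-{[tert-butyl(dimethyl)silyl]oxy}prop-1-en-2-yl)-6-ethenyl-3,6-dimethyl-2-oxooctahydro-1-benzofuran-4-yl 2-[(4S)-2,2-dimethyl-1,3-dioxolan-4-yl]prop-2-enoate | C=C[C@@]1(C)C[C@@H](OC(=O)C(=C)[C@H]2COC(C)(C)O2)[C@H]3[C@@H](OC(=O)[C@@H]3C)[C@@H]1C(=C)CO[Si](C)(C)C(C)(C)C | intermediate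
32 | (3R,3aS,4R,6R,7S,7aS)-6-ethenyl-7-(3-hydroxyprop-1-en-2-yl)-3,6-dimethyl-2-oxooctahydro-1-benzofuran-4-yl (3S)-3,4-dihydroxy-2-methylidenebutanoate (CNP0260337.1) | C=C[C@@]1(C)C[C@@H](OC(=O)C(=C)[C@H](O)CO)[C@H]2[C@@H](OC(=O)[C@@H]2C)[C@@H]1C(=C)CO | target

**Step count and risks**

Total step count: 21. Longest linear sequence: 15 steps (steps 7–21, from 11 to 32).

Steps most likely to fail:

1. Step 14. Enolisation of the β,γ-unsaturated ester by the boron bromide may give the wrong ketene acetal geometry or discriminate the enolate faces poorly, and the Lewis acid may strip the allylic silyl ethers during the long rearrangement. Fallback, from 20 back to 22: reagent control is given up. Ester 20 is treated with LiN(SiMe3)2 and Me3SiCl–Et3N in THF at −78 °C to give the trimethylsilyl ketene acetal F1 (geometry set by the solvent, as is standard for lithium ester enolates). On warming to 23 °C it rearranges through the same chair to the trimethylsilyl ester F2, formed on both faces. Mild aqueous work-up hydrolyses it to 22 together with its (2R,3S)-diastereomer F3. Because C8 is already fixed, these two acids are diastereomers and are separated by chromatography.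

2. Step 17. The ketyl of the hindered, α-branched aldehyde may be reduced on to the primary alcohol, or the enoate may be reduced directly, before the 6-exo closure takes place. Fallback, from 25 back to 27: the electron-transfer reduction is replaced by a tin-centred radical chain. Bu3SnH is added slowly with AIBN in benzene at 80 °C, so that the tributylstannyl radical adds reversibly to the aldehyde oxygen and the O-stannyl ketyl closes 6-exo onto the enoate. The adduct radical is quenched by hydrogen-atom transfer, not by a second reduction, and gives the O-tributylstannyl hydroxy ester F4. Its tin alkoxide lactonises on warming or on silica to 27, which goes on to step 18.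

3. Step 15. Hydride may attack the carbonate carbonyl of the hindered mixed anhydride and return 22, or may add to the enoate. Fallback, from 22 back to 25: the reduction–oxidation pair (steps 15 and 16) is replaced by a direct partial reduction. Acid 22 is coupled with EtSH (DCC, catalytic DMAP, CH2Cl2) to the S-ethyl thioester F5, and Fukuyama reduction (Et3SiH, Pd/CaCO3 poisoned with Pb, acetone, 23 °C) gives aldehyde 25 without passing through alcohol 24.

Further compounds
F1 | step 14 | trimethylsilyl ketene acetal of 20 (C5 substituent cis to the allyloxy oxygen) | C=C(CO[Si](C)(C)C(C)(C)C)/C=C(\OC/C=C(C)/C[C@@H](O[Si](CC)(CC)CC)/C=C(\C)C(=O)OC)O[Si](C)(C)C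
F2 | step 14 | trimethylsilyl ester of 22 and of its (2R,3S)-diastereomer (both enolate faces) | C=CC(C)(C[C@@H](O[Si](CC)(CC)CC)/C=C(\C)C(=O)OC)C(C(=O)O[Si](C)(C)C)C(=C)CO[Si](C)(C)C(C)(C)C
F3 | step 14 | (2R,3S,5R,6E)-2-(3-{[tert-butyl(dimethyl)silyl]oxy}prop-1-en-2-yl)-3-ethenyl-8-methoxy-3,7-dimethyl-8-oxo-5-[(triethylsilyl)oxy]oct-6-enoic acid | C=C[C@](C)(C[C@@H](O[Si](CC)(CC)CC)/C=C(\C)C(=O)OC)[C@@H](C(=O)O)C(=C)CO[Si](C)(C)C(C)(C)C
F4 | step 17 | O-tributylstannyl ether of hydroxy ester 26 | C=C[C@@]1(C)C[C@@H](O[Si](CC)(CC)CC)[C@H](C(C)C(=O)OC)[C@@H](O[Sn](CCCC)(CCCC)CCCC)[C@@H]1C(=C)CO[Si](C)(C)C(C)(C)C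
F5 | step 15 | S-ethyl thioester of 22 | C=C[C@@](C)(C[C@@H](O[Si](CC)(CC)CC)/C=C(\C)C(=O)OC)[C@H](C(=O)SCC)C(=C)CO[Si](C)(C)C(C)(C)C
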